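The numbers in the tables were computed on assumed constants, and the scatter is random.

A reading at 25 min catches a slow process early, so you reckon with how far it has got by then.

| setting | elm | maple | alder | oak | Saturday's | Tuesday's | Thursday's | Sunday's |
|---|---|---|---|---|---|---|---|---|
| solid substrate | 21 mM | 21 mM | 21 mM | 21 mM | 21 mM | 21 mM | 21 mM | 21 mM |
| first nucleophile | 31.5 mM | 31.5 mM | 31.5 mM | 16 mM | 31.5 mM | 31.5 mM (fed, over 10 min) | 31.5 mM | 31.5 mM (in portions, 2, over 10 min) |
| second nucleophile | 18.9 mM | 9.4 mM | 14 mM | 18.9 mM | 18.9 mM (fed, over 10 min) | 18.9 mM | 18.9 mM | 18.9 mM |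
| remark | run made earlier | run made earlier | run made earlier | run made earlier | all else is in the flask from the start; the feed brings no volume worth counting | all else is in the flask from the start; the feed brings no volume worth counting | everything together at the start | first portion at the start, last at 10 min |
| time |  |  |  |  | 25 min | 25 min | 25 min | 25 min |

| run | time / min | other capture product / % | target / % |
|---|---|---|---|
| elm | 1.33 | 0.2 | 0 |
| elm | 2.50 | 0.9 | 1.1 |
| elm | 4.00 | 1.2 | 0 |
| elm | 8.00 | 2.6 | 0.2 |
| elm | 15.0 | 5.4 | 1.3 |
| maple | 2.50 | 0 | 0.3 |
| maple | 8.00 | 1.3 | 1.4 |
| maple | 15.0 | 4.0 | 3.1 |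
| maple | 20.0 | 5.1 | 4.1 |
| maple | 30.0 | 7.6 | 5.1 |
| alder | 2.50 | 1.7 | 0.7 |
| alder | 8.00 | 2.6 | 1.3 |
| alder | 15.0 | 4.0 | 3.1 |
| alder | 20.0 | 6.5 | 2.8 |
| alder | 30.0 | 9.6 | 4.5 |
| oak | 2.50 | 0.5 | 0.3 |
| oak | 5.00 | 2.2 | 0 |
| oak | 8.00 | 2.1 | 0.4 |
| oak | 15.0 | 5.6 | 1.0 |
| oak | 30.0 | 11.8 | 1.4 |

(scatter of a reading: 0.5 percentage points)

- solid, in amounts per volume of the solution: solid substrate
- at the start none of the solid substrate is in solution

1. the flask that comes out highest in amount of other capture product, in percent of the solid substrate charged; "all alike" if 1.5 percentage points covers them all (Saturday's / Tuesday's / Thursday's / Sunday's / all alike)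
2. amount of other capture product at the end, in percent of the solid substrate charged, Saturday's
3. amount of other capture product at the end, in percent of the solid substrate charged, Tuesday's
4. amount of other capture product at the end, in percent of the solid substrate charged, Thursday's
5. amount of other capture product at the end, in percent of the solid substrate charged, Sunday's

Start with the main step alone, the supply. At 30.0 min, the two products together stand at 12.7% in maple, 14.1% in alder and 13.2% in oak. Yet maple holds 9.4 mM of second nucleophile against 18.9 mM in oak, and oak holds 16 mM of first nucleophile against 31.5 mM in maple. So I read the flow as steady, a zero-order supply with dissolving as the likely rate-limiting step. At that flow I reckon the whole charge lasts 225 min. Call this the lifetime of the solid. By this reckoning a reading at 25 min holds 11.1% of products in each of the flasks asked about.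

Now add the split. Take other capture product over target, multiply by first over second nucleophile charge, and you have a selectivity factor, read from those readings of maple, alder and oak as 5.64. With the full charges, the other capture product takes 77.2% of the flow, so my figure for Thursday's is 8.57%.

Last, add the dosing. Over the first 10 min, the steady feed, or the first of Sunday's two portions, puts on average half of the charge in the flask. With first nucleophile halved, the share for that stretch is 87.1%, which gives 9.02% for Tuesday's and Sunday's. With second nucleophile halved, the share is 62.9%, which gives 7.94% for Saturday's. My spread is 1.1 percentage points, less than the margin of 1.5 points.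

The forecast says all alike: Saturday's 7.8% (6.9% to 8.7%), Tuesday's 9.2% (8.3% to 10.2%), Thursday's 8.7% (7.8% to 9.7%), Sunday's 9.2% (8.3% to 10.2%). Its ground is that “dissolution limits the rate and capture is fast”. Its spread, 1.4 points, is wider than mine.

The flasks give Saturday's 8.00%, Tuesday's 8.90%, Thursday's 8.45% and Sunday's 8.94%, so the answer is all alike, and the forecast held. Thursday's two products sum to 11.7%, where the lifetime gave 11.1%.

    starting material → intermediate (k = 0.0200 s⁻¹)
    first nucleophile + intermediate → target (k = 1.30 M⁻¹ s⁻¹)
    second nucleophile + intermediate → other capture product (k = 46.0 M⁻¹ s⁻¹)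
    second nucleophile ⇌ dormant form (K = 6.90, k = 0.0650 s⁻¹)
    solid substrate ⇌ starting material, rate k5*(cs5 - [starting material]) while solid is left; crystals form when [starting material] > cs5 (solubility = 1.30 mM, k = 0.00140 s⁻¹)

The low solubility of the starting material is the main reason Thursday's stands so low: taking it away lifts the other capture product from 8.45% to 55.6%. The flask also holds a dormant form, 15.0 mM in Thursday's, which my number does not carry. Free second nucleophile ends at 11% of its charge in Saturday's and 11% in Tuesday's, and those two flasks end 0.9 points apart in other capture product. Now leave Thursday's flask until 1.5 h: the lifetime gives 40.0% of products. That flask gives 13.1% of target and 30.2% of other capture product, 43.3% together.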